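I choose to keep the books on the substrate, the limiting reagent of this recipe, entering each share of it against what was charged.

| setting | dawn | summer | flask |
|---|---|---|---|
| substrate | 0.39 M | 0.39 M | 0.39 M |
| free catalyst | 0.7 mol% | 1.1 mol% | 0.5 mol% |
| remark | run made earlier | run made earlier |  |
| time |  |  | 3.0 d |

| run | time / d | target / % |
|---|---|---|
| dawn | 0.0278 | 51.6 |
| dawn | 0.104 | 42.1 |
| dawn | 0.333 | 42.5 |
| dawn | 1.04 | 41.8 |
| dawn | 3.00 | 42.5 |
| summer | 0.0278 | 52.3 |
| summer | 0.104 | 43.6 |
| summer | 0.333 | 42.3 |
| summer | 1.04 | 41.9 |
| summer | 3.00 | 43.1 |

(each reading ± 0.5 percentage points)

- the moment within 3.0 d at which there is most target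
- the amount of target, in percent of the substrate charged, at that time



In both earlier runs the target stops moving from 0.333 d on. Its last three readings average 42.3% in the dawn run and 42.4% in the summer run, with a scatter of 0.5 percentage points per reading, though the loadings are 0.7 mol% and 1.1 mol%. So my first entry is one figure for both, the resting share, meaning the part of the charge that stands as target once the readings stop moving: 42.4%. The second entry is the remainder, 57.6%, which these readings do not show. These two entries close the books once the readings stop moving. Early on the books stand otherwise, since the first readings, 51.6% and 52.3%, lie above the resting share, and I enter that passing excess as target that later goes over to the remainder. For this flask, at 0.5 mol%, I commit to an early best above the resting share and an end on it.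

The forecast says 55% at 1.1 h, on the ground that “peak must exceed 52%, probably about 55%”.

This flask gives 47.3% at 0.843 h, which is 7.7 points below the forecast, with 11.8% substrate and 40.9% isomer of the product beside the target.

    substrate + free catalyst ⇌ catalyst intermediate (K = 5.30 L mol⁻¹, k = 89.6 L mol⁻¹ min⁻¹)
    catalyst intermediate → free catalyst + target (k = 10.0 min⁻¹)
    target ⇌ isomer of the product (K = 1.35, k = 0.0392 min⁻¹)

My unnamed remainder is this isomer: at 3.00 d this flask holds 57.4% of it and 42.6% target, where the resting share of 42.4% put the end. Taking away the conversion of target into isomer of the product lifts this flask's highest target from 47.3% to 100%, a larger change than taking away the undoing of catalyst intermediate gives.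

For the neighbour flask at 0.66 M, the resting share gives 42.4% at the end. The computed end there is 42.6%, after a best of 52.1%.

The runs were generated by integration from invented constants; noise was put on by code.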